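All constants stand for no real mixture; what happens was integrated by code.

At early times a molecule of Z needs two events in a row, L + D → L.D and then L.D → Z, so the question was which of these flasks gets past that double wait within its time.

the same everywhere: L 0.31 M; D 0.372 M; time 12 min
- Wednesday's: temperature 50 °C
- Sunday's: temperature −10 °C
- Thursday's: temperature 20 °C
- Tuesday's: temperature 80 °C

1. the flask that comes out highest in amount of Z, in percent of the L charged, or "all alike" when all lie within 1.5 percentage points (Wednesday's / Sunday's / Thursday's / Tuesday's / all alike)
2. Z at the end, in percent of the L charged, Wednesday's
3. Z at the end, in percent of the L charged, Sunday's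
4. Z at the end, in percent of the L charged, Thursday's
5. Z at the end, in percent of the L charged, Tuesday's

- all constants are for 50 °C and move with temperature by the activation energies

    L + D → L.D (k1 = 1.6 /M/min, Ea1 = 74.0 kJ/mol)
    L.D → Z (k2 = 0.28 /min, Ea2 = 86.0 kJ/mol)
    L + D → J (k3 = 0.19 /M/min, Ea3 = 56.0 kJ/mol)
    J → L.D (k4 = 0.32 /min, Ea4 = 102 kJ/mol)
    D → E (k5 = 1.0 × 10⁻⁴ /min, Ea5 = 108 kJ/mol)
    (constants at 50 °C)

I reckoned in powers of ten, holding [D] at its charge (the pseudo-first-order treatment) and leaving J aside. Let a be the constant of the first step times [D] times the time: while small, it is the share of L turned into L.D. Let b be the constant of the second step times the time. L.D builds up in proportion to time, so the share reaching Z is half of a times b. I moved each constant by its activation energy and set out common logarithms, coldest flask first.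

Sunday's: log a −1.87, log b −2.64, lag number −4.82

Thursday's: log a −0.370, log b −0.896, lag number −1.57

Wednesday's: log a 0.854, log b 0.526, lag number 1.08

Tuesday's: log a 1.87, log b 1.71, lag number 3.28

The lag number is the common logarithm of half of a times b, the early share of L standing as Z. Read down the columns, log b climbs 4.35 from Sunday's to Tuesday's and log a climbs 3.74, so b gains more than a, as the second step's activation energy stands 12.0 kJ/mol higher.

Read across, a negative lag number, taken back from its logarithm, is the estimate. For Sunday's I wrote 0.00152%. For Thursday's I wrote 2.71%, but a there is 42.7%, no longer small, so I took that figure as high. Wednesday's and Tuesday's stand above zero, where the rule has left its range. For Wednesday's I committed to no figure. For Tuesday's I wrote 100%, and the highest flask is Tuesday's.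

The forecast named Tuesday's, with 84% for Wednesday's (81% to 87%), 0.0015% for Sunday's, 2% for Thursday's and 99.9% for Tuesday's. Its ground for the cold flasks was that Z “builds roughly as time squared”. On Thursday's it stood below my figure.

The simulation gave Tuesday's highest, with Z at 84.0% Wednesday's, 0% Sunday's, 1.99% Thursday's and >99.9% Tuesday's. Sunday's Z printed as nothing at the asked time, but left ten times as long its lag number gains 2, since time enters squared, which gives 0.152% against the 0.134% found. A repeat of Sunday's at −35 °C reckons to log a −3.42, log b −4.44 and lag number −8.15, so a stands at 0.0384%. After 12.0 min that flask held Z at 0% and L.D at 0.0384%.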